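The cyclohexenone ring (C1, C10–C14; briarane numbering) is cut at C1–C14 and C10–C11. Its C12 ketone and C13=C14 alkene are the trace of a 1-methoxy-3-silyloxy-1,3-pentadiene, and C1=C10 that of an (E)-2-methyl enal on an arabino-configured C6–C9 chain. Because C8 carries oxygen two atoms from C10, the dienol oxygen is tied to O8 by a dimethylsilyl ketal. A type 2 intramolecular Diels–Alder reaction then forms both bonds and sets C1, C10 and C11 from C9 in one operation. Lactone (intramolecular Reformatsky), ten-membered ring (Nozaki–Hiyama–Kishi closure at C5–C6) and chloride (invertive substitution) follow.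

Key step: step 6

Remark: briarane numbering of the target is used for every intermediate (C1 quaternary ring-fusion carbon with Me-15, C2 and C3 acetoxy carbons, C4 CH2, C5 with exo-methylene C16, C6 CHCl, C7 lactone CH–O, C8 C–OH, C9 CH–OAc, C10 ring-fusion CH, C11 CH with Me-20, C12 ketone, C13=C14, C17 lactone CH with Me-18, C19 lactone C=O); compounds 1, 3 and 5 are taken as commercial.

Step 1
Reactants: 1 (E)-4-methoxybut-3-en-2-one
Product: 2 (E)-1-methoxypent-1-en-3-one
Conditions: LiN(iPr)2, THF, −78 °C; MeI, −78 → −30 °C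
Reagents that add atoms: iodomethane (CI)
Why: Kinetic α′-deprotonation of the vinylogous ester and SN2 methylation of the lithium enolate (enolate alkylation) extend the methyl ketone to the ethyl ketone that will supply C11 and its methyl group; no stereocentre is formed.

Step 2
Reactants: 3 allyloxy(tert-butyl)dimethylsilane
Product: 4 (Z)-tributyl[3-(tert-butyldimethylsilyloxy)prop-2-en-1-yl]stannane
Conditions: sec-BuLi, THF/HMPA, −78 °C; Bu3SnCl
Reagents that add atoms: tributyltin chloride (CCCC[Sn](Cl)(CCCC)CCCC)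
Why: α-Lithiation of the allyl silyl ether gives the internally chelated (Z)-oxyallyl anion, which is stannylated at the γ-carbon (metalation–stannylation), so the Z enol ether geometry of the allylstannane is fixed.

Step 3
Reactants: 5 (S)-2,2-dimethyl-1,3-dioxolane-4-carbaldehyde; 4 (Z)-tributyl[3-(tert-butyldimethylsilyloxy)prop-2-en-1-yl]stannane
Product: 6 (1S,2S)-2-(tert-butyldimethylsilyloxy)-1-[(4S)-2,2-dimethyl-1,3-dioxolan-4-yl]but-3-en-1-ol
Conditions: BF3·OEt2, CH2Cl2, −78 °C
Reagents that add atoms: none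
Why: Lewis-acid-promoted SE2′ allylstannane addition through an open antiperiplanar transition state gives the syn C8/C9 relationship, and Felkin–Anh (non-chelated) attack anti to the dioxolane C7–O bond gives the anti C7/C8 relationship, so C9 is set (S) from the (S)-aldehyde.

Step 4
Reactants: 6 (1S,2S)-2-(tert-butyldimethylsilyloxy)-1-[(4S)-2,2-dimethyl-1,3-dioxolan-4-yl]but-3-en-1-ol
Product: 8 (2E,4S,5S)-4-(tert-butyldimethylsilyloxy)-5-[(4S)-2,2-dimethyl-1,3-dioxolan-4-yl]-5-hydroxy-2-methylpent-2-enal, via silyloxy aldehyde 7 (not isolated)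
Conditions: O3, CH2Cl2, −78 °C; PPh3; then Ph3P=C(Me)CHO, PhMe, 70 °C
Reagents that add atoms: 2-(triphenylphosphoranylidene)propanal (CC(C=O)=P(c1ccccc1)(c1ccccc1)c1ccccc1)
Why: Ozonolysis of the terminal alkene and in-situ Wittig olefination with the stabilised formyl ylide, which is E-selective under thermodynamic control, give the (E)-2-methyl enal (C2, C1, C15, C10) under neutral conditions that leave the α-silyloxy centre C9 untouched.

Step 5
Reactants: 2 (E)-1-methoxypent-1-en-3-one; 8 (2E,4S,5S)-hydroxy enal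
Product: 10 silyl ketal triene (O8 of 8 linked by SiMe2 to the dienol oxygen), via dienyloxychlorosilane 9 (not isolated)
Conditions: 2, LiN(SiMe3)2, THF, −78 °C; Me2SiCl2 (5 equiv), −78 → 20 °C, then evaporation; 8, imidazole, CH2Cl2, 0 °C
Reagents that add atoms: dichlorodimethylsilane (C[Si](C)(Cl)Cl)
Why: O-Silylation of the Z lithium dienolate (α′-deprotonation of the vinylogous ester) by excess Me2SiCl2 gives the dienyloxychlorosilane, whose remaining Si–Cl bond is displaced by the only free hydroxyl of 8 (sequential silyl ketal formation), placing the (1E,3Z)-diene and the enal on one silicon atom.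

Step 6
Reactants: 10 silyl ketal triene
Product: 11 silylene-bridged cycloadduct aldehyde
Conditions: PhMe (0.01 M), BHT (cat.), 130 °C, sealed tube
Reagents that add atoms: none
Why: Thermal, concerted but asynchronous [4+2] cycloaddition of the 1-methoxy-3-silyloxy diene (C11=C12–C13=C14) to the C1=C10 enal, the closest known reaction type being the silyl-acetal-tethered type 2 intramolecular Diels–Alder reaction of 2-silyloxydienes. The cyclohexene ring (C1, C10–C14) closes by suprafacial 4+2 union of C11 with C10 and of C14 with C1, and the temporary eight-membered dioxasilocane closes as the five-atom bridge of a bicyclo[5.3.1] skeleton with the enol ether double bond C12=C13 at the bridgehead. C1 and C10 are set relative to C9: allylic 1,3-strain with the C1 methyl keeps H9 in the alkene plane, the tether holds C8 and therefore the diene on one face and leaves the silyloxy group on the other, and the E geometry of the enal places C2 trans to C9. C11 follows from the Z enol ether geometry together with the tether, which forces C9 under C12 (endo), so that the C11 methyl ends cis to C9 and to the C1 methyl; C14 (methoxy cis to the C1 methyl) is lost later. The step needs C11-to-C10 regiochemistry, secured both by the short tether (only the 1,3-bridged mode is feasible) and by the polarity match of the nucleophilic diene terminus C11 with the enal β-carbon C10, and it needs carbon–carbon instead of hetero-Diels–Alder addition at the aldehyde, secured by the absence of any Lewis acid.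

Step 7
Reactants: 11 silylene-bridged cycloadduct aldehyde
Product: 13 enone alcohol (C2 acetate; C8 hydroxyl free), via bridged allylic acetate 12 (not isolated)
Conditions: CH2=CHMgBr, THF, −78 °C; Ac2O, −78 → 0 °C; then 1 M HCl, THF, 0 °C
Reagents that add atoms: vinylmagnesium bromide (C=C[Mg]Br); acetic anhydride (CC(=O)OC(C)=O)
Why: Felkin–Anh addition of the Grignard reagent to the neopentyl aldehyde on the rigid bicycle, anti to the larger ring carbon C10 and past the C1 methyl group, should set C2 as in the target, the alkoxide is acetylated in the flask, and brief cold aqueous acid then hydrolyses both Si–O bonds of the ketal and eliminates methanol from the β-methoxy ketone to give the C13=C14 enone without enolising C11.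

Step 8
Reactants: 13 enone alcohol
Product: 14 C8 ketone
Conditions: Dess–Martin periodinane, NaHCO3, CH2Cl2, 0 → 20 °C
Reagents that add atoms: none
Why: Dess–Martin oxidation of the only free (secondary) hydroxyl gives the C8 ketone under buffered conditions that should not epimerise C7 or C9.

Step 9
Reactants: 14 C8 ketone
Product: 15 keto diol
Conditions: AcOH/H2O (4:1), 35 °C
Reagents that add atoms: none
Why: Acid hydrolysis of the terminal isopropylidene ketal is faster than cleavage of the hindered secondary silyl ether and leaves the allylic acetate intact.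

Step 10
Reactants: 15 keto diol
Product: 16 C6 triethylsilyl ether
Conditions: Et3SiCl, imidazole, CH2Cl2, −40 °C
Reagents that add atoms: chlorotriethylsilane (CC[Si](Cl)(CC)CC)
Why: Silylation is selective for the primary C6 hydroxyl over the hindered secondary C7 hydroxyl next to the ketone (steric differentiation at low temperature).

Step 11
Reactants: 16 C6 triethylsilyl ether
Product: 17 C7 2-bromopropanoate
Conditions: 2-bromopropanoyl bromide, pyridine, CH2Cl2, −20 °C
Reagents that add atoms: 2-bromopropanoyl bromide (CC(Br)C(=O)Br)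
Why: Acylation of the remaining C7 hydroxyl with the acid bromide installs the α-bromo ester next to the C8 ketone; the bromide-bearing carbon is a mixture of epimers that converge in the next step.

Step 12
Reactants: 17 C7 2-bromopropanoate
Product: 18 hydroxy lactone
Conditions: Zn dust (activated with Me3SiCl), THF, 40 °C
Reagents that add atoms: none
Why: Intramolecular Reformatsky reaction: the zinc ester enolate tethered through O7 adds to the C8 ketone and closes the γ-lactone by a 5-exo-trig aldol from the face that keeps the large C9 substituent trans to C6 on the new ring (C8 hydroxyl cis to C6), while the C17 methyl should take the less hindered position trans to C9, which is also the thermodynamic one at this epimerisable centre.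

Step 13
Reactants: 18 hydroxy lactone
Product: 19 C3 aldehyde
Conditions: O3, CH2Cl2/pyridine, −78 °C (Sudan red indicator); PPh3
Reagents that add atoms: ozone ([O-][O+]=O)
Why: Ozone cleaves the electron-richer terminal vinyl group much faster than the conjugated C13=C14 alkene (indicator-controlled ozonolysis with reductive work-up), giving the α-acetoxy aldehyde at C3.

Step 14
Reactants: 19 C3 aldehyde
Product: 20 2-bromoallyl carbinol
Conditions: In powder, 2,3-dibromopropene, THF/H2O (1:1), 20 °C
Reagents that add atoms: 2,3-dibromoprop-1-ene (C=C(Br)CBr)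
Why: Indium-mediated Barbier allylation is selective for the aldehyde over ketone, enone and lactone, and Felkin–Anh attack anti to the C2–OAc bond should give the 2,3-anti carbinol required for C3; any acetyl migration from O2 to O3 is harmless because both oxygens end as acetates.

Step 15
Reactants: 20 2-bromoallyl carbinol
Product: 21 C2,C3 diacetate
Conditions: Ac2O, pyridine, DMAP (cat.), CH2Cl2, 0 °C
Reagents that add atoms: acetic anhydride (CC(=O)OC(C)=O)
Why: Acetylation of the free secondary hydroxyl gives the diacetate, while the hindered tertiary C8 hydroxyl should not react under these mild conditions.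

Step 16
Reactants: 21 C2,C3 diacetate
Product: 22 C6 aldehyde
Conditions: (COCl)2, DMSO, CH2Cl2, −78 → −40 °C; Et3N, −78 → −20 °C
Reagents that add atoms: none
Why: Primary triethylsilyl ethers are oxidised directly to aldehydes under Swern conditions (the chlorosulfonium salt cleaves the Si–O bond), which unmasks the C6 aldehyde in one operation and leaves the tertiary hydroxyl and the secondary silyl ether untouched.

Step 17
Reactants: 22 C6 aldehyde
Product: 23 macrocyclic allylic alcohols (C6 epimers)
Conditions: CrCl2 (10 equiv), NiCl2 (2 mol %), DMSO, 20 °C, slow addition to 0.002 M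
Reagents that add atoms: none
Why: Nozaki–Hiyama–Kishi reaction: nickel-catalysed formation of the alkenylchromium species from the 2-bromoalkene and its aldehyde-selective intramolecular addition should close the ten-membered ring (10-exo addition under high dilution) and create the C5 exo-methylene; the configuration of the new C6 carbinol is of no consequence because it is removed in step 18.

Step 18
Reactants: 23 macrocyclic allylic alcohols (C6 epimers)
Product: 24 C6 α-methylene ketone
Conditions: Dess–Martin periodinane, NaHCO3, CH2Cl2, 0 °C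
Reagents that add atoms: none
Why: Dess–Martin oxidation converges both C6 epimers to the α-methylene ketone, the tertiary C8 hydroxyl being inert.

Step 19
Reactants: 24 C6 α-methylene ketone
Product: 25 (6R)-allylic alcohol
Conditions: Me4NBH(OAc)3, MeCN/AcOH (1:1), −30 °C
Reagents that add atoms: none
Why: Evans–Saksena reduction: the triacetoxyborohydride binds the tertiary C8 hydroxyl and delivers hydride intramolecularly through a chair transition state with C5 equatorial, which should give the 6,8-anti (6,7-syn) alcohol and is chemoselective for the β-hydroxy ketone over the cyclohexenone.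

Step 20
Reactants: 25 (6R)-allylic alcohol
Product: 26 (6S)-chloride
Conditions: PPh3, hexachloroacetone, CH2Cl2, −20 → 0 °C
Reagents that add atoms: hexachloroacetone (O=C(C(Cl)(Cl)Cl)C(Cl)(Cl)Cl)
Why: The alkoxyphosphonium salt is displaced by chloride in an SN2 reaction with inversion and without allylic transposition (Appel-type chlorination), converting the (6R)-alcohol into the (6S)-chloride of the target; the tertiary hydroxyl does not react.

Step 21
Reactants: 26 (6S)-chloride
Product: 27 C9 alcohol
Conditions: HF·pyridine, THF, 0 → 20 °C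
Reagents that add atoms: none
Why: Fluoride-mediated cleavage of the remaining silyl ether frees the C9 hydroxyl under acidic, non-epimerising conditions compatible with acetates, lactone, enone and allylic chloride.

Step 22
Reactants: 27 C9 alcohol
Product: 28 CNP0391614.1
Conditions: Ac2O, pyridine, DMAP (cat.), CH2Cl2, 0 → 20 °C
Reagents that add atoms: acetic anhydride (CC(=O)OC(C)=O)
Why: Acetylation of the secondary C9 hydroxyl completes the triacetate, the tertiary C8 hydroxyl remaining free as in the target.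

Compound list
1 | (E)-4-methoxybut-3-en-2-one | CO/C=C/C(C)=O | starting material
2 | (E)-1-methoxypent-1-en-3-one | CO/C=C/C(=O)CC | intermediate
3 | allyloxy(tert-butyl)dimethylsilane | C=CCO[Si](C)(C)C(C)(C)C | starting material
4 | (Z)-tributyl[3-(tert-butyldimethylsilyloxy)prop-2-en-1-yl]stannane | CCCC[Sn](CCCC)(CCCC)C/C=C\O[Si](C)(C)C(C)(C)C | intermediate
5 | (S)-2,2-dimethyl-1,3-dioxolane-4-carbaldehyde | O=C[C@@H]1COC(C)(C)O1 | starting material
6 | (1S,2S)-2-(tert-butyldimethylsilyloxy)-1-[(4S)-2,2-dimethyl-1,3-dioxolan-4-yl]but-3-en-1-ol (C6–C10; O8 free, O9 silylated) | C=C[C@H](O[Si](C)(C)C(C)(C)C)[C@@H](O)[C@@H]1COC(C)(C)O1 | intermediate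
7 | (2R,3S)-2-(tert-butyldimethylsilyloxy)-3-[(4S)-2,2-dimethyl-1,3-dioxolan-4-yl]-3-hydroxypropanal | O=C[C@H](O[Si](C)(C)C(C)(C)C)[C@@H](O)[C@@H]1COC(C)(C)O1 | intermediate (not isolated)
8 | (2E,4S,5S)-4-(tert-butyldimethylsilyloxy)-5-[(4S)-2,2-dimethyl-1,3-dioxolan-4-yl]-5-hydroxy-2-methylpent-2-enal | O=C/C(C)=C/[C@H](O[Si](C)(C)C(C)(C)C)[C@@H](O)[C@@H]1COC(C)(C)O1 | intermediate
9 | chloro{[(2Z,4E)-5-methoxypenta-2,4-dien-3-yl]oxy}dimethylsilane | CO/C=C/C(=C/C)O[Si](C)(C)Cl | intermediate (not isolated)
10 | silyl ketal triene: O8 of 8 joined through SiMe2 to the enol oxygen of the (2Z,4E)-5-methoxypenta-2,4-dien-3-yl unit | O=C/C(C)=C/[C@H](O[Si](C)(C)C(C)(C)C)[C@@H](O[Si](C)(C)O/C(=C\C)/C=C/OC)[C@@H]1COC(C)(C)O1 | intermediate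
11 | silylene-bridged cycloadduct aldehyde: cyclohexene C1/C10–C14 with methyl and formyl (C2) on C1, methoxy on C14 and methyl on C11 both cis to the C1 methyl, C12=C13 enol ether with O12 bridged by SiMe2 to O8 (bicyclo[5.3.1]), C9 (S)-OTBS, C7 in the (S)-dioxolane | O=C[C@@]2(C)[C@H](OC)C=C(O3)[C@H](C)[C@@H]2[C@H](O[Si](C)(C)C(C)(C)C)[C@@H](O[Si]3(C)C)[C@@H]1COC(C)(C)O1 | intermediate
12 | bridged allylic acetate: 11 with the formyl group converted into CH(OAc)CH=CH2, C2 configured as in the target | C=C[C@H](OC(C)=O)[C@@]2(C)[C@H](OC)C=C(O3)[C@H](C)[C@@H]2[C@H](O[Si](C)(C)C(C)(C)C)[C@@H](O[Si]3(C)C)[C@@H]1COC(C)(C)O1 | intermediate (not isolated)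
13 | enone alcohol: cyclohex-2-enone (C12 ketone, C13=C14) with methyl and CH(OAc)CH=CH2 on C1, methyl on C11, side chain CH(OTBS)–CH(OH)–dioxolane on C10; C1, C2, C9, C10, C11 as in the target | C=C[C@H](OC(C)=O)[C@@]2(C)C=CC(=O)[C@H](C)[C@@H]2[C@H](O[Si](C)(C)C(C)(C)C)[C@@H](O)[C@@H]1COC(C)(C)O1 | intermediate
14 | C8 ketone: 13 with the C8 carbinol oxidised | C=C[C@H](OC(C)=O)[C@@]2(C)C=CC(=O)[C@H](C)[C@@H]2[C@H](O[Si](C)(C)C(C)(C)C)C(=O)[C@@H]1COC(C)(C)O1 | intermediate
15 | keto diol: 14 without the isopropylidene group (C6 and C7 hydroxyls free) | C=C[C@H](OC(C)=O)[C@@]2(C)C=CC(=O)[C@H](C)[C@@H]2[C@H](O[Si](C)(C)C(C)(C)C)C(=O)[C@@H](O)CO | intermediate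
16 | C6 triethylsilyl ether of 15 | C=C[C@H](OC(C)=O)[C@@]2(C)C=CC(=O)[C@H](C)[C@@H]2[C@H](O[Si](C)(C)C(C)(C)C)C(=O)[C@@H](O)CO[Si](CC)(CC)CC | intermediate
17 | C7 2-bromopropanoate of 16 (epimers at CHBr) | C=C[C@H](OC(C)=O)[C@@]2(C)C=CC(=O)[C@H](C)[C@@H]2[C@H](O[Si](C)(C)C(C)(C)C)C(=O)[C@@H](OC(=O)C(C)Br)CO[Si](CC)(CC)CC | intermediate
18 | hydroxy lactone: γ-lactone C19–O–C7 with C8 tertiary hydroxyl and C17 methyl as in the target, C6 as CH2OSiEt3 | C=C[C@H](OC(C)=O)[C@@]2(C)C=CC(=O)[C@H](C)[C@@H]2[C@H](O[Si](C)(C)C(C)(C)C)[C@]2(O)[C@@H](C)C(=O)O[C@H]2CO[Si](CC)(CC)CC | intermediate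
19 | C3 aldehyde: 18 with the vinyl group cleaved to the C2-acetoxy aldehyde | O=C[C@H](OC(C)=O)[C@@]2(C)C=CC(=O)[C@H](C)[C@@H]2[C@H](O[Si](C)(C)C(C)(C)C)[C@]2(O)[C@@H](C)C(=O)O[C@H]2CO[Si](CC)(CC)CC | intermediate
20 | 2-bromoallyl carbinol: C3 hydroxyl (as in the target) and CH2–C(Br)=CH2 (C4, C5, C16) | C=C(Br)C[C@H](O)[C@H](OC(C)=O)[C@@]2(C)C=CC(=O)[C@H](C)[C@@H]2[C@H](O[Si](C)(C)C(C)(C)C)[C@]2(O)[C@@H](C)C(=O)O[C@H]2CO[Si](CC)(CC)CC | intermediate
21 | C2,C3 diacetate of 20 | C=C(Br)C[C@H](OC(C)=O)[C@H](OC(C)=O)[C@@]2(C)C=CC(=O)[C@H](C)[C@@H]2[C@H](O[Si](C)(C)C(C)(C)C)[C@]2(O)[C@@H](C)C(=O)O[C@H]2CO[Si](CC)(CC)CC | intermediate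
22 | C6 aldehyde: 21 with CH2OSiEt3 oxidised to CHO | C=C(Br)C[C@H](OC(C)=O)[C@H](OC(C)=O)[C@@]2(C)C=CC(=O)[C@H](C)[C@@H]2[C@H](O[Si](C)(C)C(C)(C)C)[C@]2(O)[C@@H](C)C(=O)O[C@H]2C=O | intermediate
23 | macrocyclic allylic alcohols: briarane skeleton with C5 exo-methylene and C6 hydroxyl (both C6 epimers), C9 OTBS | C=C1C[C@H](OC(C)=O)[C@H](OC(C)=O)[C@@]2(C)C=CC(=O)[C@H](C)[C@@H]2[C@H](O[Si](C)(C)C(C)(C)C)[C@]2(O)[C@@H](C)C(=O)O[C@H]2C1O | intermediate
24 | C6 α-methylene ketone | C=C1C[C@H](OC(C)=O)[C@H](OC(C)=O)[C@@]2(C)C=CC(=O)[C@H](C)[C@@H]2[C@H](O[Si](C)(C)C(C)(C)C)[C@]2(O)[C@@H](C)C(=O)O[C@H]2C1=O | intermediate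
25 | (6R)-allylic alcohol (C6 hydroxyl syn to O7) | C=C1C[C@H](OC(C)=O)[C@H](OC(C)=O)[C@@]2(C)C=CC(=O)[C@H](C)[C@@H]2[C@H](O[Si](C)(C)C(C)(C)C)[C@]2(O)[C@@H](C)C(=O)O[C@H]2[C@@H]1O | intermediate
26 | (6S)-chloride with C9 OTBS | C=C1C[C@H](OC(C)=O)[C@H](OC(C)=O)[C@@]2(C)C=CC(=O)[C@H](C)[C@@H]2[C@H](O[Si](C)(C)C(C)(C)C)[C@]2(O)[C@@H](C)C(=O)O[C@H]2[C@H]1Cl | intermediate
27 | C9 alcohol (9-deacetyl target) | C=C1C[C@H](OC(C)=O)[C@H](OC(C)=O)[C@@]2(C)C=CC(=O)[C@H](C)[C@@H]2[C@H](O)[C@]2(O)[C@@H](C)C(=O)O[C@H]2[C@H]1Cl | intermediate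
28 | CNP0391614.1 | C=C1C[C@H](OC(C)=O)[C@H](OC(C)=O)[C@@]2(C)C=CC(=O)[C@H](C)[C@@H]2[C@H](OC(C)=O)[C@]2(O)[C@@H](C)C(=O)O[C@H]2[C@H]1Cl | target

Total step count: 22. Longest linear sequence: 21 steps (steps 2–22, from 3 to 28); step 1 makes the side component 2, which enters in step 5, and 5 enters in step 3.

Steps most likely to fail

Step 6. The thermal cycloaddition of the β-branched, trisubstituted enal may be slower than desilylation or decomposition of the silyl ketal. The fallback sets out from 2 and 8 and returns at 13; it keeps the tether but uses the far more reactive 1-amino-3-silyloxy diene. Exchange of the methoxy group of 2 with dimethylamine should give (E)-1-(dimethylamino)pent-1-en-3-one F1. KN(SiMe3)2 and then excess Me2SiCl2 should give the aminodienyloxychlorosilane F2. Imidazole-mediated union with 8 should give the amino silyl ketal F3, which is expected to cyclise at or slightly above room temperature to the amino cycloadduct F4. Vinylmagnesium bromide followed by Ac2O should give the bridged amino acetate F5, and 1 M HCl should hydrolyse the silyl ketal and expel dimethylamine to give 13.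

Step 7. Facial selectivity in the Grignard addition to the C2 aldehyde may be poor. The fallback sets out from 11 and returns at 13 through 12; it sets C2 by reagent control. Vinylmagnesium bromide with aqueous quench should give the C2-epimeric allylic alcohols F6. MnO2 should oxidise them to the vinyl ketone F7. Reduction with (R)-2-methyl-CBS-oxazaborolidine and catecholborane at −78 °C, in which the quaternary C1 acts as the large group and the silyl enol ether is not hydroborated, should give the single allylic alcohol F8. Acetylation (Ac2O, pyridine, DMAP) should give 12, and 1 M HCl then gives 13.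

Step 17. Nickel insertion into the 2-bromoalkene may be slow, so that intermolecular coupling and reduction of the aldehyde compete with ten-membered ring closure. The fallback sets out from 19 and returns at 23; the ring is closed by nickel-catalysed reductive coupling of an alkyne with the aldehyde. Indium-mediated propargylation of 19 with propargyl bromide should give the homopropargylic alcohol F9. Acetylation should give the alkynyl diacetate F10. Swern oxidation of the triethylsilyl ether should give the ynal F11. Ni(cod)2, a bulky N-heterocyclic carbene ligand and Et3SiH under high dilution should form the C5–C6 bond at the internal alkyne carbon and give the macrocyclic exo-methylene allylic triethylsilyl ether F12 (C6 epimers). AcOH/THF/H2O should remove the triethylsilyl group to give 23.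

Further compounds
F1 | step 6 | (E)-1-(dimethylamino)pent-1-en-3-one | CN(C)/C=C/C(=O)CC
F2 | step 6 | chloro{[(2Z,4E)-5-(dimethylamino)penta-2,4-dien-3-yl]oxy}dimethylsilane | CN(C)/C=C/C(=C/C)O[Si](C)(C)Cl
F3 | step 6 | amino silyl ketal (10 with NMe2 in place of OMe) | O=C/C(C)=C/[C@H](O[Si](C)(C)C(C)(C)C)[C@@H](O[Si](C)(C)O/C(=C\C)/C=C/N(C)C)[C@@H]1COC(C)(C)O1
F4 | step 6 | amino cycloadduct (11 with NMe2 at C14) | O=C[C@@]2(C)[C@H](N(C)C)C=C(O3)[C@H](C)[C@@H]2[C@H](O[Si](C)(C)C(C)(C)C)[C@@H](O[Si]3(C)C)[C@@H]1COC(C)(C)O1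
F5 | step 6 | bridged amino acetate (12 with NMe2 at C14) | C=C[C@H](OC(C)=O)[C@@]2(C)[C@H](N(C)C)C=C(O3)[C@H](C)[C@@H]2[C@H](O[Si](C)(C)C(C)(C)C)[C@@H](O[Si]3(C)C)[C@@H]1COC(C)(C)O1
F6 | step 7 | bridged allylic alcohols (C2 epimers) | C=CC(O)[C@@]2(C)[C@H](OC)C=C(O3)[C@H](C)[C@@H]2[C@H](O[Si](C)(C)C(C)(C)C)[C@@H](O[Si]3(C)C)[C@@H]1COC(C)(C)O1
F7 | step 7 | bridged vinyl ketone | C=CC(=O)[C@@]2(C)[C@H](OC)C=C(O3)[C@H](C)[C@@H]2[C@H](O[Si](C)(C)C(C)(C)C)[C@@H](O[Si]3(C)C)[C@@H]1COC(C)(C)O1
F8 | step 7 | bridged allylic alcohol with C2 as in the target | C=C[C@H](O)[C@@]2(C)[C@H](OC)C=C(O3)[C@H](C)[C@@H]2[C@H](O[Si](C)(C)C(C)(C)C)[C@@H](O[Si]3(C)C)[C@@H]1COC(C)(C)O1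
F9 | step 17 | homopropargylic alcohol (C3 hydroxyl, C4–C5≡C16H) | C#CC[C@H](O)[C@H](OC(C)=O)[C@@]2(C)C=CC(=O)[C@H](C)[C@@H]2[C@H](O[Si](C)(C)C(C)(C)C)[C@]2(O)[C@@H](C)C(=O)O[C@H]2CO[Si](CC)(CC)CC
F10 | step 17 | alkynyl diacetate | C#CC[C@H](OC(C)=O)[C@H](OC(C)=O)[C@@]2(C)C=CC(=O)[C@H](C)[C@@H]2[C@H](O[Si](C)(C)C(C)(C)C)[C@]2(O)[C@@H](C)C(=O)O[C@H]2CO[Si](CC)(CC)CC
F11 | step 17 | ynal (C6 aldehyde) | C#CC[C@H](OC(C)=O)[C@H](OC(C)=O)[C@@]2(C)C=CC(=O)[C@H](C)[C@@H]2[C@H](O[Si](C)(C)C(C)(C)C)[C@]2(O)[C@@H](C)C(=O)O[C@H]2C=O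
F12 | step 17 | macrocyclic allylic triethylsilyl ether (C6 epimers) | C=C1C[C@H](OC(C)=O)[C@H](OC(C)=O)[C@@]2(C)C=CC(=O)[C@H](C)[C@@H]2[C@H](O[Si](C)(C)C(C)(C)C)[C@]2(O)[C@@H](C)C(=O)O[C@H]2C1O[Si](CC)(CC)CC
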